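**Retrosynthetic overview**
1. Broussonetine S ⇐ hydrogenation and global deprotection of the (E)-allylic alcohol 17.
2. C1′–C2′ bond and the C1′ carbinol centre ⇐ Ni-catalysed carbinol C–H alkenylation of the C2-symmetric N-Boc diol 8 with terminal alkyne 16 (fragment union).
3. Diol 8 ⇐ two rounds of trans-selective BnOCH2MgCl addition to a cyclic nitrone (3 → 5 → 6), starting from (3R,4R)-pyrrolidine-3,4-diol.
4. Alkyne 16 ⇐ alkyne-zipper isomerisation of the homopropargylic alcohol made from hept-1-yne and (R)-epoxide 12 (Co-salen kinetic resolution; from pent-4-en-1-ol).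
5. Rings: the pyrrolidine is the only ring in the target; it is carried intact from compound 1 and no further ring is formed (the epoxide in 11/12 is transient).

Assumption: (3R,4R)-pyrrolidine-3,4-diol (usually sold as its hydrochloride) is taken as commercially available; the salt is neutralised in situ in step 1.

**Core fragment**

Step 1
Reactants: 1, (3R,4R)-pyrrolidine-3,4-diol
Product: 2, (3R,4R)-3,4-bis[(tert-butyldimethylsilyl)oxy]pyrrolidine
Conditions: TBSCl (2.4 equiv), imidazole (5 equiv), DMF, 0 °C → rt; MeOH/aq NaHCO3 work-up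
Reagents that add atoms: TBSCl, CC(C)(C)[Si](C)(C)Cl
Why: O-silylation of both secondary alcohols; any N–Si bond is hydrolysed on work-up, and no stereocentre is touched.

Step 2
Reactants: 2
Product: 3, (3R,4R)-3,4-bis[(tert-butyldimethylsilyl)oxy]-3,4-dihydro-2H-pyrrole 1-oxide
Conditions: MeReO3 (2 mol %), urea·H2O2 (3 equiv), MeOH, 0 °C → rt
Reagents that add atoms: hydrogen peroxide (urea adduct), OO
Why: Metal-catalysed peroxide oxidation of a secondary amine to the nitrone via the hydroxylamine; the amine is C2-symmetric, so only one nitrone can form.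

Step 3
Reactants: 3
Product: 4, (2R,3R,4R)-2-[(benzyloxy)methyl]-3,4-bis[(tert-butyldimethylsilyl)oxy]pyrrolidin-1-ol
Conditions: BnOCH2MgCl (from BnOCH2Cl, Mg, cat. HgCl2, THF, −10 °C), THF, −78 → 0 °C
Reagents that add atoms: (benzyloxy)methylmagnesium chloride, Cl[Mg]COCc1ccccc1
Why: Grignard addition to a cyclic nitrone occurs anti to the adjacent C3 silyloxy group, setting C2 as R (2,3-trans).

Step 4
Reactants: 4
Product: 5, (2R,3R,4R)-2-[(benzyloxy)methyl]-3,4-bis[(tert-butyldimethylsilyl)oxy]-3,4-dihydro-2H-pyrrole 1-oxide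
Conditions: activated MnO2 (1.5 equiv), CH2Cl2, 0 °C → rt
Reagents that add atoms: none
Why: MnO2 dehydrogenation of the N-hydroxypyrrolidine gives the aldonitrone, because the C5–H anti to the C4–OSi bond is removed preferentially whereas the only C2–H is syn to C3–OSi.

Step 5
Reactants: 5
Product: 6, (2R,3R,4R,5R)-2,5-bis[(benzyloxy)methyl]-3,4-bis[(tert-butyldimethylsilyl)oxy]pyrrolidin-1-ol
Conditions: BnOCH2MgCl (2 equiv), THF, −78 → 0 °C
Reagents that add atoms: (benzyloxy)methylmagnesium chloride, Cl[Mg]COCc1ccccc1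
Why: Second nitrone Grignard addition, anti to the C4 silyloxy group and to the C2 arm, sets C5 as R and gives the all-trans, C2-symmetric skeleton.

Step 6
Reactants: 6
Product: 7, [(2R,3R,4R,5R)-3,4-bis[(tert-butyldimethylsilyl)oxy]pyrrolidine-2,5-diyl]dimethanol
Conditions: H2 (1 atm), 20% Pd(OH)2/C, EtOH–AcOH (20:1), rt; NaHCO3 work-up
Reagents that add atoms: none
Why: Pd-catalysed hydrogenolysis cleaves both benzyl ethers and the N–O bond, while the secondary TBS ethers survive the weakly acidic, non-methanolic medium.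

Step 7
Reactants: 7
Product: 8, tert-butyl (2R,3R,4R,5R)-3,4-bis[(tert-butyldimethylsilyl)oxy]-2,5-bis(hydroxymethyl)pyrrolidine-1-carboxylate
Conditions: Boc2O (1.5 equiv), NaHCO3, THF–H2O, rt → 40 °C
Reagents that add atoms: Boc2O, CC(C)(C)OC(=O)OC(=O)OC(C)(C)C
Why: Chemoselective N-acylation (carbamate formation) of the amine in the presence of the primary alcohols under mild base that avoids silyl migration.

**Side-chain fragment**

Step 8
Reactants: 9, pent-4-en-1-ol
Product: 10, 5-(benzyloxy)pent-1-ene
Conditions: NaH, BnBr, cat. Bu4NI, THF, 0 °C → rt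
Reagents that add atoms: benzyl bromide, BrCc1ccccc1
Why: Williamson etherification; the benzyl ether is stable to the strong bases used later and is removed in the final hydrogenation.

Step 9
Reactants: 10
Product: 11, rac-2-[3-(benzyloxy)propyl]oxirane
Conditions: mCPBA, CH2Cl2, 0 °C → rt
Reagents that add atoms: mCPBA, OOC(=O)c1cccc(Cl)c1
Why: Prilezhaev epoxidation of the terminal alkene.

Step 10
Reactants: 11
Product: 12, (R)-2-[3-(benzyloxy)propyl]oxirane
Conditions: (R,R)-(salen)Co(III)OAc (0.5 mol %), H2O (0.55 equiv), THF (minimal), 0 °C → rt; epoxide separated from diol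
Reagents that add atoms: none
Why: Jacobsen hydrolytic kinetic resolution hydrolyses the (S)-epoxide and leaves (R)-12 in ≥99% ee, which fixes the future C10′ centre. I assigned the (R,R)-catalyst/(R)-epoxide pairing from memory, so confirm by optical rotation and use the antipodal catalyst if reversed.

Step 11
Reactants: 12; 13, hept-1-yne
Product: 14, (R)-1-(benzyloxy)dodec-6-yn-4-ol
Conditions: 13, n-BuLi, THF, −78 °C; BF3·OEt2; then 12, −78 °C
Reagents that add atoms: none
Why: Yamaguchi (BF3-mediated) alkynylation opens the epoxide at the terminal carbon, so the carbinol centre is untouched.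

Step 12
Reactants: 14
Product: 15, (S)-12-(benzyloxy)dodec-1-yn-9-ol
Conditions: KH, H2N(CH2)3NH2 (KAPA), 0 °C → rt
Reagents that add atoms: none
Why: Alkyne-zipper isomerisation moves the triple bond to the chain end (driven by acetylide formation); the carbinol, held as its alkoxide, is not deprotonated, so configuration is retained (the R→S change is only a CIP priority change).

Step 13
Reactants: 15
Product: 16, (9S)-12-(benzyloxy)-9-[(tert-butyldimethylsilyl)oxy]dodec-1-yne
Conditions: TBSCl, imidazole, DMF, rt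
Reagents that add atoms: TBSCl, CC(C)(C)[Si](C)(C)Cl
Why: Standard silylation of the secondary alcohol so that only the core carbinols can be dehydrogenated in the coupling.

**Fragment union and end game**

Step 14
Reactants: 8 (2.5 equiv, excess recovered); 16
Product: 17, tert-butyl (2R,3R,4R,5R)-2-[(1R,2E,10S)-13-(benzyloxy)-10-[(tert-butyldimethylsilyl)oxy]-1-hydroxytridec-2-en-1-yl]-3,4-bis[(tert-butyldimethylsilyl)oxy]-5-(hydroxymethyl)pyrrolidine-1-carboxylate
Conditions: Ni(cod)2 (10 mol %), IMes (12 mol %), toluene, 70 °C; 16 added by syringe pump over 8 h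
Reagents that add atoms: none
Why: Proposed new method: a redox-neutral Ni(0)/NHC carbinol C–H alkenylation in which Ni dehydrogenates one CH2OH of 8 to a metal-bound α-amino aldehyde (β-H elimination from the Ni alkoxide), aldehyde/alkyne oxidative cyclisation forms C1′–C2′ at the unsubstituted alkyne carbon (small NHC, syn addition, hence the linear E-alkene), and the borrowed hydride is returned by C–H reductive elimination. The two CH2OH groups of 8 are homotopic, so mono-coupling gives one constitutional isomer, and Felkin–Anh attack (C2–N bond anti to the forming bond) sets C1′ as R. The closest known reactions are Ni(0)/NHC redox-neutral coupling of primary alcohols with internal alkynes to allylic alcohols and the anti-selective Ni/NHC/silane reductive coupling of α-amino aldehydes with alkynes; neither has been shown for a terminal alkyne with an N-Boc β-amino alcohol or with 1,2-stereoinduction.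

Step 15
Reactants: 17
Product: 18, tert-butyl (2R,3R,4R,5R)-2-[(1R,10S)-10-[(tert-butyldimethylsilyl)oxy]-1,13-dihydroxytridecyl]-3,4-bis[(tert-butyldimethylsilyl)oxy]-5-(hydroxymethyl)pyrrolidine-1-carboxylate
Conditions: H2 (1 atm), 20% Pd(OH)2/C, EtOAc–MeOH, rt
Reagents that add atoms: none
Why: Heterogeneous hydrogenation saturates the C2′=C3′ alkene and hydrogenolyses the benzyl ether without touching any stereocentre.

Step 16
Reactants: 18
Product: 19, broussonetine S
Conditions: 3 M HCl in MeOH, rt; then Dowex 50WX8 (H+), elute with aq NH3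
Reagents that add atoms: none
Why: Acidic methanolysis removes the three TBS ethers and the Boc group in one operation, and ion exchange delivers the free base.

**Compound list**
1 | (3R,4R)-pyrrolidine-3,4-diol | C1NC[C@@H](O)[C@@H]1O | starting material
2 | (3R,4R)-3,4-bis(TBSO)pyrrolidine | C1NC[C@@H](O[Si](C)(C)C(C)(C)C)[C@@H]1O[Si](C)(C)C(C)(C)C | intermediate
3 | (3R,4R)-3,4-bis(TBSO)-3,4-dihydro-2H-pyrrole 1-oxide | C1=[N+]([O-])C[C@@H](O[Si](C)(C)C(C)(C)C)[C@@H]1O[Si](C)(C)C(C)(C)C | intermediate
4 | (2R,3R,4R)-2-[(benzyloxy)methyl]-3,4-bis(TBSO)pyrrolidin-1-ol | c1ccccc1COC[C@H]1N(O)C[C@@H](O[Si](C)(C)C(C)(C)C)[C@@H]1O[Si](C)(C)C(C)(C)C | intermediate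
5 | (2R,3R,4R)-2-[(benzyloxy)methyl]-3,4-bis(TBSO)-3,4-dihydro-2H-pyrrole 1-oxide | c1ccccc1COC[C@H]1[N+]([O-])=C[C@@H](O[Si](C)(C)C(C)(C)C)[C@@H]1O[Si](C)(C)C(C)(C)C | intermediate
6 | (2R,3R,4R,5R)-2,5-bis[(benzyloxy)methyl]-3,4-bis(TBSO)pyrrolidin-1-ol | c1ccccc1COC[C@H]1N(O)[C@H](COCc2ccccc2)[C@@H](O[Si](C)(C)C(C)(C)C)[C@@H]1O[Si](C)(C)C(C)(C)C | intermediate
7 | [(2R,3R,4R,5R)-3,4-bis(TBSO)pyrrolidine-2,5-diyl]dimethanol | OC[C@H]1N[C@H](CO)[C@@H](O[Si](C)(C)C(C)(C)C)[C@@H]1O[Si](C)(C)C(C)(C)C | intermediate
8 | tert-butyl (2R,3R,4R,5R)-3,4-bis(TBSO)-2,5-bis(hydroxymethyl)pyrrolidine-1-carboxylate | OC[C@H]1N(C(=O)OC(C)(C)C)[C@H](CO)[C@@H](O[Si](C)(C)C(C)(C)C)[C@@H]1O[Si](C)(C)C(C)(C)C | intermediate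
9 | pent-4-en-1-ol | OCCCC=C | starting material
10 | 5-(benzyloxy)pent-1-ene | C=CCCCOCc1ccccc1 | intermediate
11 | rac-2-[3-(benzyloxy)propyl]oxirane | c1ccccc1COCCCC1CO1 | intermediate
12 | (R)-2-[3-(benzyloxy)propyl]oxirane | c1ccccc1COCCC[C@@H]1CO1 | intermediate
13 | hept-1-yne | CCCCCC#C | starting material
14 | (R)-1-(benzyloxy)dodec-6-yn-4-ol | c1ccccc1COCCC[C@@H](O)CC#CCCCCC | intermediate
15 | (S)-12-(benzyloxy)dodec-1-yn-9-ol | c1ccccc1COCCC[C@@H](O)CCCCCCC#C | intermediate
16 | (9S)-12-(benzyloxy)-9-(TBSO)dodec-1-yne | c1ccccc1COCCC[C@@H](O[Si](C)(C)C(C)(C)C)CCCCCCC#C | intermediate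
17 | N-Boc (E)-allylic alcohol coupling product (full name in step 14) | c1ccccc1COCCC[C@@H](O[Si](C)(C)C(C)(C)C)CCCCCC/C=C/[C@@H](O)[C@H]1N(C(=O)OC(C)(C)C)[C@H](CO)[C@@H](O[Si](C)(C)C(C)(C)C)[C@@H]1O[Si](C)(C)C(C)(C)C | intermediate
18 | saturated N-Boc tris-TBS tetrol (full name in step 15) | OCCC[C@@H](O[Si](C)(C)C(C)(C)C)CCCCCCCC[C@@H](O)[C@H]1N(C(=O)OC(C)(C)C)[C@H](CO)[C@@H](O[Si](C)(C)C(C)(C)C)[C@@H]1O[Si](C)(C)C(C)(C)C | intermediate
19 | broussonetine S, (2R,3R,4R,5R)-2-[(1R,10S)-1,10,13-trihydroxytridecyl]-5-(hydroxymethyl)pyrrolidine-3,4-diol | OCCC[C@@H](O)CCCCCCCC[C@@H](O)[C@H]1N[C@H](CO)[C@@H](O)[C@@H]1O | target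

**Totals**
- Total steps: 16.
- Longest linear sequence: 10 (steps 1–7, then 14–16); the side chain is a separate 6-step branch (steps 8–13).

**Three steps most likely to fail, with fallbacks**
1. Step 14 (proposed new Ni-catalysed carbinol C–H alkenylation; risks are alkyne oligomerisation, over-coupling to the bis-adduct and modest dr). Fallback using known chemistry: treat 8 with NaH/THF so one CH2OH closes onto the Boc group as a bicyclic oxazolidinone, leaving one free CH2OH. Oxidise that alcohol with Dess–Martin periodinane and add the (E)-alkenylzinc made from 16 by Schwartz hydrozirconation and Me2Zn transmetalation. Finish with H2/Pd, KOH/EtOH–H2O carbamate hydrolysis and HCl/MeOH; if dr is poor, oxidise to the enone and reduce with a CBS catalyst.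
2. Step 12 (alkyne zipper; risks are incomplete migration or attack on the benzyl ether). Fallback: avoid isomerisation by opening epoxide 12 with the Grignard reagent of 7-bromo-1-(trimethylsilyl)hept-1-yne (two steps from hept-6-yn-1-ol) under CuI catalysis, then TBS protection and K2CO3/MeOH desilylation to give 16.
3. Step 5 (second addition of the thermally labile α-alkoxy Grignard to the more hindered nitrone). Fallback: add vinylmagnesium bromide to 5 as a hydroxymethyl surrogate, cleave N–O with Zn/AcOH, protect with Boc2O, and convert the vinyl group by ozonolysis/NaBH4. Hydrogenolysis of the remaining benzyl ether then gives 8, or the mono-alcohol can be used directly in the coupling.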